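**Assumption:** the target SMILES has no stereocentre and no stable stereogenic axis, so the molecule is achiral and "single enantiomer" imposes no requirement. The only stereo-element in the route is the transient E-enone of the chalcone.

## Retrosynthetic overview

1. Not taken: the usual union of two fully C-prenylated halves, which needs a regio-defined 3-(1,1-dimethylallyl)phloroacetophenone. Instead the C8–C(quaternary) bond is cut first: a late aromatic Claisen rearrangement of a 7-O-prenyl ether on the intact flavonol. That ether doubles as the 7-OH protecting group from the A-ring's first step.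
2. Both vicinal B-ring prenyl groups are cut together: one double Stille prenylation of a 2,3-dibromobenzaldehyde made from vanillin via 5,6-dibromovanillin.
3. Rings A and B are bought as arenes (phloroacetophenone, vanillin). The pyranone C ring is the only ring formed, by aldol condensation then alkaline-peroxide oxidative cyclisation. This closure is conventional; the non-obvious parts are points 1 and 2.
4. End game: Claisen (O7 to C8, with allyl inversion giving the reverse prenyl), then removal of three MOM groups.

## Route

**Step 1**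
Reactants: 1 vanillin; 2 bromine
Product: 3, 2,3-dibromo-4-hydroxy-5-methoxybenzaldehyde (5,6-dibromovanillin)
Conditions: Br2 (2.3 equiv), Fe powder (cat.), NaOAc, AcOH, rt → 40 °C
Reagents that add atoms: bromine, BrBr
Why: Electrophilic aromatic bromination; the first Br goes ortho to the phenol (C5) and the second, Fe-catalysed, goes para to OMe (C6), as in the classical preparation of this compound.

**Step 2**
Reactants: 3
Product: 4, 2,3-dibromo-4,5-dihydroxybenzaldehyde
Conditions: AlCl3 (1.3 equiv), pyridine (4.5 equiv), CH2Cl2, reflux; then 2 M HCl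
Reagents that add atoms: none
Why: Chelation-assisted AlCl3–pyridine demethylation of an o-hydroxyanisole; aldehyde and aryl bromides are untouched.

**Step 3**
Reactants: 4; 5 chloromethyl methyl ether (MOMCl)
Product: 6, 2,3-dibromo-4,5-bis(methoxymethoxy)benzaldehyde
Conditions: MOMCl (3 equiv), i-Pr2NEt (4 equiv), CH2Cl2, 0 °C → rt
Reagents that add atoms: MOMCl, COCCl
Why: Williamson-type O-alkylation of both phenols; MOM ethers survive the later base, Pd, alkaline peroxide and 200 °C steps.

**Step 4**
Reactants: 6; 7 tributyl(3-methylbut-2-en-1-yl)stannane (2.6 equiv)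
Product: 8, 4,5-bis(methoxymethoxy)-2,3-bis(3-methylbut-2-en-1-yl)benzaldehyde
Conditions: Pd(PPh3)4 (10 mol %), DMF, 100 °C, Ar
Reagents that add atoms: prenyltributylstannane, CCCC[Sn](CCCC)(CCCC)CC=C(C)C
Why: Double Stille coupling; prenylstannanes transfer to aryl-Pd at the α-carbon to give linear prenyl arenes, and bromobenzaldehydes and MOM ethers tolerate the neutral conditions.

**Step 5**
Reactants: 9, 2,4,6-trihydroxyacetophenone; 10 prenyl bromide (1.05 equiv)
Product: 11, 1-[2,6-dihydroxy-4-(3-methylbut-2-en-1-yloxy)phenyl]ethan-1-one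
Conditions: K2CO3 (1.1 equiv), acetone, reflux
Reagents that add atoms: prenyl bromide, CC(C)=CCBr
Why: Williamson etherification at the 4-OH, which is para to the acetyl group, not hydrogen-bonded and therefore the most acidic phenol.

**Step 6**
Reactants: 11; 5 MOMCl
Product: 12, 1-[2-hydroxy-6-(methoxymethoxy)-4-(3-methylbut-2-en-1-yloxy)phenyl]ethan-1-one
Conditions: MOMCl (1.1 equiv), i-Pr2NEt (1.5 equiv), CH2Cl2, 0 °C
Reagents that add atoms: MOMCl, COCCl
Why: Mono-O-alkylation of a symmetric diol; once one OH is capped the other is locked in a hydrogen bond to the ketone and does not react under amine base.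

**Step 7**
Reactants: 12; 8
Product: 13, (E)-3-[4,5-bis(methoxymethoxy)-2,3-bis(3-methylbut-2-en-1-yl)phenyl]-1-[2-hydroxy-6-(methoxymethoxy)-4-(3-methylbut-2-en-1-yloxy)phenyl]prop-2-en-1-one
Conditions: 50 % aq KOH, EtOH, rt, 48 h
Reagents that add atoms: none (both partners are listed reactants)
Why: Claisen–Schmidt aldol condensation gives the thermodynamic E-enone; MOM ethers, the prenyl ether and C-prenyl groups are base-stable.

**Step 8**
Reactants: 13; 14 hydrogen peroxide
Product: 15, 2-[4,5-bis(methoxymethoxy)-2,3-bis(3-methylbut-2-en-1-yl)phenyl]-3-hydroxy-5-(methoxymethoxy)-7-(3-methylbut-2-en-1-yloxy)-4H-chromen-4-one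
Conditions: 30 % H2O2, 2 M NaOH, MeOH/THF, 0 °C → rt
Reagents that add atoms: hydrogen peroxide, OO
Why: Algar–Flynn–Oyamada oxidative cyclisation; the only free phenol (2'-OH) closes the pyranone and the dihydroflavonol is oxidised to the flavonol, while hydroperoxide anion does not attack the electron-rich prenyl alkenes.

**Step 9**
Reactants: 15
Product: 16, 2-[4,5-bis(methoxymethoxy)-2,3-bis(3-methylbut-2-en-1-yl)phenyl]-3,7-dihydroxy-5-(methoxymethoxy)-8-(2-methylbut-3-en-2-yl)-4H-chromen-4-one
Conditions: PhNEt2, 195 °C (sealed tube or microwave), Ar, 1–2 h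
Reagents that add atoms: none
Why: Aromatic Claisen [3,3] rearrangement with allyl inversion; with 5-O capped as MOM (no 5-OH chelate), chromone bond fixation (C7=C8) and the less hindered C8 site direct migration to C8, giving the 1,1-dimethylallyl group and freeing 7-OH.

**Step 10**
Reactants: 16
Product: 17, Broussoflavonol C, 2-[4,5-dihydroxy-2,3-bis(3-methylbut-2-en-1-yl)phenyl]-3,5,7-trihydroxy-8-(2-methylbut-3-en-2-yl)-4H-chromen-4-one
Conditions: 3 M aq HCl, MeOH/THF, 45 °C, monitored; NaHCO3 quench
Reagents that add atoms: none
Why: Acid-catalysed acetal hydrolysis of the three aryl MOM ethers under mild conditions of the type routinely used on ortho-prenyl phenols without chroman formation.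

## Compound list

1 | vanillin | COc1cc(C=O)ccc1O | starting material
2 | bromine | BrBr | starting material (reagent)
3 | 2,3-dibromo-4-hydroxy-5-methoxybenzaldehyde | COc1cc(C=O)c(Br)c(Br)c1O | intermediate
4 | 2,3-dibromo-4,5-dihydroxybenzaldehyde | O=Cc1cc(O)c(O)c(Br)c1Br | intermediate
5 | chloromethyl methyl ether | COCCl | starting material (reagent)
6 | 2,3-dibromo-4,5-bis(methoxymethoxy)benzaldehyde | O=Cc1cc(OCOC)c(OCOC)c(Br)c1Br | intermediate
7 | tributyl(3-methylbut-2-en-1-yl)stannane | CCCC[Sn](CCCC)(CCCC)CC=C(C)C | starting material (reagent)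
8 | 4,5-bis(methoxymethoxy)-2,3-bis(3-methylbut-2-en-1-yl)benzaldehyde | O=Cc1cc(OCOC)c(OCOC)c(CC=C(C)C)c1CC=C(C)C | intermediate
9 | 2,4,6-trihydroxyacetophenone | CC(=O)c1c(O)cc(O)cc1O | starting material
10 | prenyl bromide (1-bromo-3-methylbut-2-ene) | CC(C)=CCBr | starting material (reagent)
11 | 1-[2,6-dihydroxy-4-(3-methylbut-2-en-1-yloxy)phenyl]ethan-1-one | CC(=O)c1c(O)cc(OCC=C(C)C)cc1O | intermediate
12 | 1-[2-hydroxy-6-(methoxymethoxy)-4-(3-methylbut-2-en-1-yloxy)phenyl]ethan-1-one | CC(=O)c1c(O)cc(OCC=C(C)C)cc1OCOC | intermediate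
13 | (E)-chalcone from 12 and 8 | COCOc1cc(OCC=C(C)C)cc(O)c1C(=O)/C=C/c1cc(OCOC)c(OCOC)c(CC=C(C)C)c1CC=C(C)C | intermediate
14 | hydrogen peroxide | OO | starting material (reagent)
15 | 3-hydroxy-5-(methoxymethoxy)-7-(prenyloxy)-2-[4,5-bis(methoxymethoxy)-2,3-diprenylphenyl]-4H-chromen-4-one | COCOc1cc(OCC=C(C)C)cc2oc(-c3cc(OCOC)c(OCOC)c(CC=C(C)C)c3CC=C(C)C)c(O)c(=O)c12 | intermediate
16 | 3,7-dihydroxy-5-(methoxymethoxy)-8-(2-methylbut-3-en-2-yl)-2-[4,5-bis(methoxymethoxy)-2,3-diprenylphenyl]-4H-chromen-4-one | COCOc1cc(O)c(C(C)(C)C=C)c2oc(-c3cc(OCOC)c(OCOC)c(CC=C(C)C)c3CC=C(C)C)c(O)c(=O)c12 | intermediate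
17 | Broussoflavonol C | C=CC(C)(C)c1c(O)cc(O)c2c(=O)c(O)c(-c3cc(O)c(O)c(CC=C(C)C)c3CC=C(C)C)oc12 | target

## Summary

**Total step count:** 10.
**Longest linear sequence:** 8 steps (1 → 2 → 3 → 4 → 7 → 8 → 9 → 10, from vanillin); the A-ring branch is 2 steps.

**Three steps most likely to fail**

1. **Step 9 (late Claisen).** Risks are C6 versus C8 regiochemistry, and abnormal-Claisen or dihydrofuran by-products from the new 7-OH next to the 1,1-dimethylallyl group. Fallback: do the [3,3] shift on acetophenone 12, where the chelated 2-OH directs migration to C3. Then cap the new 4-OH as MOM and carry the C-prenylated ketone through steps 7–8; the hindered chelated OH is the only free phenol, so ring closure must place the group at C8.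

2. **Step 8 (oxidative cyclisation).** A 6'-alkoxy chalcone with a hindered B ring can divert to the aurone. Fallback: abandon the chalcone and use a Baker–Venkataraman sequence. Oxidise 8 to the acid (Pinnick), esterify with 12, rearrange with LiHMDS and cyclodehydrate to the flavone. Then install the 3-OH by C3-lithiation (LDA), B(OMe)3 and H2O2, which spares the prenyl alkenes.

3. **Step 4 (double Stille on a hindered vicinal dibromide).** Risks are incomplete second coupling, some γ (reverse-prenyl) transfer, and allylation of the aldehyde. Fallback: drop the double coupling and use a stepwise route from a 2-bromo-4,5-dihydroxybenzaldehyde derivative. Put in the C6' prenyl by a single Stille coupling, and make the C5' prenyl by aromatic Claisen rearrangement of a 4-O-(1,1-dimethylallyl) ether (from 3-chloro-3-methylbut-1-yne O-alkylation and Lindlar reduction). That rearrangement can share the thermolysis of step 9.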